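**Assumption:** carotenoid numbering is used (ring carbon bearing the chain = C6, ring carbonyl = C3). The SMILES carries opposite descriptors at the two ring stereocentres (6S,6'R), so the target is the all-E meso diastereomer and is made as that single stereoisomer. Racemic compounds are written without a descriptor at the ring carbon.

## Retrosynthetic overview

- The two carbonyl carbons are 1,26-related (even), so one chain bond must join two like-polarity carbons. The cut is at C11=C12 and C11'=C12', giving two enantiomeric C15 allylic tetrazolyl sulfones and the C10 dialdehyde.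
- In each union (Julia–Kocienski) C11, formerly an ester carbonyl carbon, acts as an α-sulfonyl carbanion and is joined to an aldehyde carbon.
- The (R)-sulfone is attached first (C25 aldehyde) and the (S)-sulfone second, which fixes the R/S (meso) relationship. Both sulfones come from one racemate by resolution, so neither enantiomer is discarded.
- The racemic keto sulfone comes from (±)-α-ionone by C2 olefination, ring allylic oxidation and ester → thioether → sulfone.
- No ring is formed: both cyclohexenone rings are carried in with α-ionone, and only their C3 oxidation level is adjusted before the chain is assembled.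

## Route

Step 1
Reactants: 1 (±)-α-ionone; 2 triethyl phosphonoacetate
Product: 3 ethyl (2E,4E)-3-methyl-5-(2,6,6-trimethylcyclohex-2-en-1-yl)penta-2,4-dienoate (racemic)
Conditions: NaH, THF, 0 → 65 °C; chromatography (2Z isomer removed)
Reagents that add atoms: none
Why: Horner–Wadsworth–Emmons olefination of the methyl ketone by the stabilised phosphonate anion gives mainly the 2E dienoate without touching the ring, and no stereocentre is created.

Step 2
Reactants: 3 ethyl α-ionylideneacetate
Product: 4 ethyl (2E,4E)-3-methyl-5-(2,6,6-trimethyl-4-oxocyclohex-2-en-1-yl)penta-2,4-dienoate (racemic)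
Conditions: t-BuOOH (70% aq), CrO3 (5 mol%), CH2Cl2, 20 °C
Reagents that add atoms: tert-butyl hydroperoxide, CC(C)(C)OO
Why: Chromium-catalysed allylic oxidation attacks the only allylic CH2 of the ring alkene while the electron-poor dienoate is left alone, as known for α-ionone and α-ionylideneacetates.

Step 3
Reactants: 4 racemic keto ester
Product: 5 (2E,4E)-5-(4-hydroxy-2,6,6-trimethylcyclohex-2-en-1-yl)-3-methylpenta-2,4-dien-1-ol (racemic; both carbinol epimers)
Conditions: i-Bu2AlH (4 equiv), CH2Cl2, −78 → 0 °C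
Reagents that add atoms: none
Why: 1,2-Hydride reduction takes the dienoate to the primary allylic alcohol and unavoidably the enone to the allylic carbinol; the new carbinol centre forms as an epimer mixture that is irrelevant because step 5 removes it.

Step 4
Reactants: 5 racemic diol; 6 1-phenyl-1H-tetrazole-5-thiol
Product: 7 5-{[(2E,4E)-5-(4-hydroxy-2,6,6-trimethylcyclohex-2-en-1-yl)-3-methylpenta-2,4-dien-1-yl]sulfanyl}-1-phenyl-1H-tetrazole (racemic; both carbinol epimers)
Conditions: PPh3, DIAD, THF, −20 → 0 °C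
Reagents that add atoms: none
Why: Mitsunobu thioetherification with one equivalent of the acidic thiol is selective for the unhindered primary dienylic alcohol over the hindered secondary ring carbinol.

Step 5
Reactants: 7 hydroxy sulfide
Product: 8 5-{[(2E,4E)-3-methyl-5-(2,6,6-trimethyl-4-oxocyclohex-2-en-1-yl)penta-2,4-dien-1-yl]sulfanyl}-1-phenyl-1H-tetrazole (racemic)
Conditions: MnO2 (activated, excess), CH2Cl2, 20 °C
Reagents that add atoms: none
Why: MnO2 oxidation of the allylic ring carbinol converges both epimers on the enone and does not oxidise the thioether.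

Step 6
Reactants: 8 keto sulfide
Product: 9 5-{[(2E,4E)-3-methyl-5-(2,6,6-trimethyl-4-oxocyclohex-2-en-1-yl)penta-2,4-dien-1-yl]sulfonyl}-1-phenyl-1H-tetrazole (racemic)
Conditions: H2O2 (30% aq), (NH4)6Mo7O24·4H2O (10 mol%), EtOH, 0 → 20 °C
Reagents that add atoms: hydrogen peroxide, OO
Why: Molybdate-catalysed peroxide oxidation takes the sulfide through the sulfoxide to the sulfone; under these non-basic conditions neither the enone alkene nor the diene is epoxidised.

Step 7
Reactants: 9 racemic keto sulfone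
Product: 10 5-{[(2E,4E)-3-methyl-5-[(1R)-2,6,6-trimethyl-4-oxocyclohex-2-en-1-yl]penta-2,4-dien-1-yl]sulfonyl}-1-phenyl-1H-tetrazole; 11 the (1S) enantiomer
Conditions: preparative HPLC on cellulose tris(3,5-dimethylphenylcarbamate), hexane/i-PrOH, 20 °C
Reagents that add atoms: none
Why: Resolution by chromatography on a chiral stationary phase delivers both enantiomers of the single, neutral-stable stereocentre (assigned by CD against 3-oxo-α-ionone of known configuration), and both are consumed because the target is meso.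

Step 8
Reactants: 10 (R)-keto sulfone; 12 (2E,4E,6E)-2,7-dimethylocta-2,4,6-trienedial
Product: 14 (2E,4E,6E,8E,10E,12E)-2,7,11-trimethyl-13-[(1R)-2,6,6-trimethyl-4-oxocyclohex-2-en-1-yl]trideca-2,4,6,8,10,12-hexaenal, via 11Z C25 aldehyde 13 (not isolated)
Conditions: 10, LiN(SiMe3)2 (1.0 equiv), THF, −78 °C; cannulate into 12 (3 equiv), THF, −78 → 0 °C; then heptane, 90 °C; chromatography
Reagents that add atoms: none
Why: Julia–Kocienski olefination in which C11 adds as an α-sulfonyl carbanion to one aldehyde carbon of excess 12 and Smiles rearrangement with loss of SO2 forges C11=C12; the sulfonyl CH2 is estimated to be several pK units more acidic than the ring γ-H, so the stereocentre should survive at −78 °C, and the hindered 11Z fraction is equilibrated thermally to all-E.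

Step 9
Reactants: 11 (S)-keto sulfone; 14 (R)-C25 keto aldehyde
Product: 16 (6S,6'R)-ε,ε-carotene-3,3'-dione (all-E), via 11Z dione 15 (not isolated)
Conditions: 11, LiN(SiMe3)2 (1.0 equiv), THF, −78 °C; then 14, −78 → 0 °C; then heptane, 90 °C; crystallisation
Reagents that add atoms: none
Why: The second Julia–Kocienski olefination again joins a carbanion-type former carbonyl carbon to an aldehyde carbon; adding the (S)-sulfone to the (R)-aldehyde can only give the (6S,6'R) compound since both stereocentres come unchanged from step 7, and heating converts the 11Z fraction to the all-E isomer, which crystallises.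

## Compound list

1 | (±)-α-ionone | CC(=O)/C=C/C1C(C)=CCCC1(C)C | starting material
2 | triethyl phosphonoacetate | CCOC(=O)CP(=O)(OCC)OCC | starting material
3 | ethyl (2E,4E)-3-methyl-5-(2,6,6-trimethylcyclohex-2-en-1-yl)penta-2,4-dienoate (racemic) | CCOC(=O)/C=C(C)/C=C/C1C(C)=CCCC1(C)C | intermediate
4 | ethyl (2E,4E)-3-methyl-5-(2,6,6-trimethyl-4-oxocyclohex-2-en-1-yl)penta-2,4-dienoate (racemic) | CCOC(=O)/C=C(C)/C=C/C1C(C)=CC(=O)CC1(C)C | intermediate
5 | (2E,4E)-5-(4-hydroxy-2,6,6-trimethylcyclohex-2-en-1-yl)-3-methylpenta-2,4-dien-1-ol (racemic, carbinol epimers) | OC/C=C(C)/C=C/C1C(C)=CC(O)CC1(C)C | intermediate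
6 | 1-phenyl-1H-tetrazole-5-thiol | Sc1nnnn1-c1ccccc1 | starting material
7 | 5-{[(2E,4E)-5-(4-hydroxy-2,6,6-trimethylcyclohex-2-en-1-yl)-3-methylpenta-2,4-dien-1-yl]sulfanyl}-1-phenyl-1H-tetrazole (racemic, carbinol epimers) | CC1=CC(O)CC(C)(C)C1/C=C/C(C)=C/CSc1nnnn1-c1ccccc1 | intermediate
8 | 5-{[(2E,4E)-3-methyl-5-(2,6,6-trimethyl-4-oxocyclohex-2-en-1-yl)penta-2,4-dien-1-yl]sulfanyl}-1-phenyl-1H-tetrazole (racemic) | CC1=CC(=O)CC(C)(C)C1/C=C/C(C)=C/CSc1nnnn1-c1ccccc1 | intermediate
9 | 5-{[(2E,4E)-3-methyl-5-(2,6,6-trimethyl-4-oxocyclohex-2-en-1-yl)penta-2,4-dien-1-yl]sulfonyl}-1-phenyl-1H-tetrazole (racemic) | CC1=CC(=O)CC(C)(C)C1/C=C/C(C)=C/CS(=O)(=O)c1nnnn1-c1ccccc1 | intermediate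
10 | (R)-keto sulfone: 5-{[(2E,4E)-3-methyl-5-[(1R)-2,6,6-trimethyl-4-oxocyclohex-2-en-1-yl]penta-2,4-dien-1-yl]sulfonyl}-1-phenyl-1H-tetrazole | CC1=CC(=O)CC(C)(C)[C@H]1/C=C/C(C)=C/CS(=O)(=O)c1nnnn1-c1ccccc1 | intermediate
11 | (S)-keto sulfone: 5-{[(2E,4E)-3-methyl-5-[(1S)-2,6,6-trimethyl-4-oxocyclohex-2-en-1-yl]penta-2,4-dien-1-yl]sulfonyl}-1-phenyl-1H-tetrazole | CC1=CC(=O)CC(C)(C)[C@@H]1/C=C/C(C)=C/CS(=O)(=O)c1nnnn1-c1ccccc1 | intermediate
12 | (2E,4E,6E)-2,7-dimethylocta-2,4,6-trienedial (C10 dialdehyde) | O=C/C(C)=C/C=C/C=C(C)/C=O | starting material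
13 | 11Z C25 aldehyde: (2E,4E,6E,8Z,10E,12E)-2,7,11-trimethyl-13-[(1R)-2,6,6-trimethyl-4-oxocyclohex-2-en-1-yl]trideca-2,4,6,8,10,12-hexaenal | CC1=CC(=O)CC(C)(C)[C@H]1/C=C/C(C)=C/C=C\C(C)=C\C=C\C=C(C)\C=O | intermediate
14 | (2E,4E,6E,8E,10E,12E)-2,7,11-trimethyl-13-[(1R)-2,6,6-trimethyl-4-oxocyclohex-2-en-1-yl]trideca-2,4,6,8,10,12-hexaenal ((6R)-3-oxo-12'-apo-ε-caroten-12'-al) | CC1=CC(=O)CC(C)(C)[C@H]1/C=C/C(C)=C/C=C/C(C)=C/C=C/C=C(C)/C=O | intermediate
15 | 11Z dione: (11Z,6S,6'R)-ε,ε-carotene-3,3'-dione | CC1=CC(=O)CC(C)(C)[C@@H]1/C=C/C(C)=C/C=C\C(C)=C\C=C\C=C(C)\C=C\C=C(C)\C=C\[C@H]1C(C)=CC(=O)CC1(C)C | intermediate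
16 | (all-E,6S,6'R)-ε,ε-carotene-3,3'-dione (meso) | CC1=CC(=O)CC(C)(C)[C@@H]1/C=C/C(C)=C/C=C/C(C)=C/C=C/C=C(C)/C=C/C=C(C)/C=C/[C@H]1C(C)=CC(=O)CC1(C)C | target

## Count and risks

Total step count: 9. Longest linear sequence: 9 (steps 1 to 9).

**Step 9 (and the carbanion chemistry in general).** The ring γ-hydrogen at C6 of the free 3-oxo ring is acidic, and it is more so in the polyenal 14. Any proton transfer to the sulfonyl carbanion would epimerise C6 and give the inseparable (6R,6'R)/(6S,6'S) diastereomers, detectable by chiral HPLC. The fallback masks the ketones during the carbanion steps. It sets out from 10 and 11 and returns at 16.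
- Luche reduction (NaBH4, CeCl3·7H2O, MeOH, −40 °C) of 10 gives the (R)-hydroxy sulfone F1, and of 11 the (S)-hydroxy sulfone F2, each as a pair of carbinol epimers whose ring γ-hydrogen is no longer acidic.
- The dianion of F1 (2.1 equiv LiN(SiMe3)2) is coupled with excess 12 to give the C25 hydroxy aldehyde F3.
- The dianion of F2 is coupled with F3, with the same thermal equilibration, to give (6S,6'R)-ε,ε-carotene-3,3'-diol F4.
- MnO2 oxidation of both allylic carbinols under neutral conditions leads back to 16.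

**Step 8.** Mono-olefination of a symmetrical dialdehyde can give double olefination or conjugate addition, and excess 12 has to be removed. The fallback uses a desymmetrised linchpin. It sets out from 12 and returns at 14.
- 12 is converted (HC(OMe)3, MeOH, cat. pyridinium p-toluenesulfonate; separation from the statistical mixture) into the mono-dimethyl acetal F5.
- Lithiated 10 is coupled with F5 (1.1 equiv) and equilibrated thermally to give the C25 keto acetal F6.
- Mild hydrolysis (aqueous oxalic acid, acetone, 20 °C) frees the aldehyde and gives 14.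

**Step 2.** The allylic oxidation of the dienoate may give low yield or attack at the doubly allylic ring CH. The fallback moves the oxidation ahead of the olefination. It sets out from 1 and returns at 4.
- 1 itself, the best-precedented substrate, is oxidised with the same CrO3/t-BuOOH system to 3-oxo-α-ionone F7.
- F7 is then olefinated with 2/NaH chemoselectively at the side-chain methyl ketone to give 4. The ring carbonyl is a hindered, vinylogous cyclohexenone, and side-chain-selective olefination of such diketones is known from abscisic acid work.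

## Further compounds

F1 | step 9 | (R)-hydroxy sulfone: 5-{[(2E,4E)-5-[(1R)-4-hydroxy-2,6,6-trimethylcyclohex-2-en-1-yl]-3-methylpenta-2,4-dien-1-yl]sulfonyl}-1-phenyl-1H-tetrazole (carbinol epimers) | CC1=CC(O)CC(C)(C)[C@H]1/C=C/C(C)=C/CS(=O)(=O)c1nnnn1-c1ccccc1
F2 | step 9 | (S)-hydroxy sulfone: 5-{[(2E,4E)-5-[(1S)-4-hydroxy-2,6,6-trimethylcyclohex-2-en-1-yl]-3-methylpenta-2,4-dien-1-yl]sulfonyl}-1-phenyl-1H-tetrazole (carbinol epimers) | CC1=CC(O)CC(C)(C)[C@@H]1/C=C/C(C)=C/CS(=O)(=O)c1nnnn1-c1ccccc1
F3 | step 9 | C25 hydroxy aldehyde: (2E,4E,6E,8E,10E,12E)-13-[(1R)-4-hydroxy-2,6,6-trimethylcyclohex-2-en-1-yl]-2,7,11-trimethyltrideca-2,4,6,8,10,12-hexaenal (carbinol epimers) | CC1=CC(O)CC(C)(C)[C@H]1/C=C/C(C)=C/C=C/C(C)=C/C=C/C=C(C)/C=O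
F4 | step 9 | (all-E,6S,6'R)-ε,ε-carotene-3,3'-diol (carbinol epimers) | CC1=CC(O)CC(C)(C)[C@@H]1/C=C/C(C)=C/C=C/C(C)=C/C=C/C=C(C)/C=C/C=C(C)/C=C/[C@H]1C(C)=CC(O)CC1(C)C
F5 | step 8 | mono-dimethyl acetal: (2E,4E,6E)-8,8-dimethoxy-2,7-dimethylocta-2,4,6-trienal | O=C/C(C)=C/C=C/C=C(C)/C(OC)OC
F6 | step 8 | C25 keto acetal: (4R)-4-[(1E,3E,5E,7E,9E,11E)-13,13-dimethoxy-3,7,12-trimethyltrideca-1,3,5,7,9,11-hexaen-1-yl]-3,5,5-trimethylcyclohex-2-en-1-one | CC1=CC(=O)CC(C)(C)[C@H]1/C=C/C(C)=C/C=C/C(C)=C/C=C/C=C(C)/C(OC)OC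
F7 | step 2 | 3-oxo-α-ionone (racemic): 4-[(1E)-3-oxobut-1-en-1-yl]-3,5,5-trimethylcyclohex-2-en-1-one | CC(=O)/C=C/C1C(C)=CC(=O)CC1(C)C
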